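**Plan** (the target is 12α,15β-dihydroxygibberellic acid; positions C1–C19 are numbered as in gibberellins)

- Retrosynthesis: open ring A at C1=C2 (metathesis) and C3–C4 (aldol); open ring D at C13–C16; put C7 back between C6 and C8, so ring B becomes a six-membered 6-diazo-7-ketone. Further cuts are C4–C5 (Michael), C10–C1 (vinyl addition), C8–C15 (decarboxylative allylation), and C8–C14 with C9–C11 (Diels–Alder).
- Forward: rings B (six-membered, C5–C10 plus C7) and C form together in an asymmetric quinone Diels–Alder reaction; the activating ester on C8 is exchanged for the C15–C17 allyl group; vinyl addition/propionylation at C10 and an intramolecular Michael addition build the 19,10-lactone; an acrolein aldol adds C2–C3.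
- Then ring B is contracted (step 11), ring D is closed by palladium cycloalkenylation of the enediol ether, C12 and C15 are set by oxidation/reduction, and ring A is closed last by metathesis.
- Stereochemistry: C9 comes from the chiral Lewis acid. All other centers are relayed from it: C8 (allyl cis to H9), C10 (convex-face addition), C5 (cis-fused lactone), C4/C3 (lactone-enolate aldol), C6 (thermodynamic), C13 (bridge), C12 and C15 (hydride on the open faces).
- Enabling feature: C6 of ring B carries the C7 carboxyl and lies between C5 and the quaternary C8. With C7 kept in the ring as a ketone, that ketone has only one enolizable neighbor (C6), so a diazo group goes there regiospecifically, and a 1,2-shift of the C7–C8 bond onto C6 turns the cyclohexanone into the cyclopentane with C7 as the exocyclic carboxyl.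

Key step: step 11

The pybox ligand in step 4 is defined as the antipode that gives the drawn enantiomer of 6.

Step 1
Reactants: 1 2,5-dihydroxybenzoic acid
Product: 2 allyl 2,5-dihydroxybenzoate
Conditions: allyl bromide, KHCO3, DMF, 40 °C
Reagents that add atoms: allyl bromide, C=CCBr
Why: SN2 O-alkylation of the carboxylate should esterify the acid selectively, because KHCO3 does not deprotonate the phenols.

Step 2
Reactants: 3 butane-2,3-dione
Product: 4 2,3-bis(tert-butyldimethylsilyloxy)buta-1,3-diene
Conditions: t-BuMe2SiOTf, Et3N, CH2Cl2, 0 °C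
Reagents that add atoms: tert-butyldimethylsilyl trifluoromethanesulfonate, CC(C)(C)[Si](C)(C)OS(=O)(=O)C(F)(F)F
Why: Double silyl enol ether formation from a 1,2-diketone with a silyl triflate and an amine base is the standard route to 2,3-bis(silyloxy)dienes and creates no stereocenter.

Step 3
Reactants: 2 allyl 2,5-dihydroxybenzoate
Product: 5 allyl 3,6-dioxocyclohexa-1,4-diene-1-carboxylate
Conditions: Ag2O, MgSO4, Et2O, 23 °C; filtered and used at once
Reagents that add atoms: none
Why: Ag2O oxidation of a hydroquinone to the quinone is a standard way to make 2-carboalkoxy-1,4-benzoquinones, which are sensitive and are therefore used directly.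

Step 4
Reactants: 5 allyl 3,6-dioxocyclohexa-1,4-diene-1-carboxylate; 4 2,3-bis(tert-butyldimethylsilyloxy)buta-1,3-diene
Product: 6 cis-fused Diels–Alder adduct (rings B and C; allyl ester on C8 cis to H9; C7 and C10 ketones; C5=C6; C12=C13 bis-TBS enediol ether)
Conditions: Gd(OTf)3 (10 mol%), Ph-pybox (12 mol%, enantiomer giving 6 as drawn), 4 Å MS, CH2Cl2, −78 °C
Reagents that add atoms: none
Why: Catalytic enantioselective quinone Diels–Alder reaction in which two-point binding of the β-keto ester to the chiral Gd(OTf)3–pybox Lewis acid activates the ester-bearing C8=C9 bond and shields one face; suprafacial addition makes the C8 ester and H9 cis and sets C9 absolutely, and the C2-symmetric diene removes any regiochemical question.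

Step 5
Reactants: 6 cis-fused Diels–Alder adduct
Product: 7 8-allyl enedione (allyl on C8 cis to H9)
Conditions: Pd(PPh3)4 (5 mol%), THF, 25 °C
Reagents that add atoms: none
Why: Tsuji decarboxylative allylation, in which zerovalent palladium ionizes the allyl β-keto ester, CO2 is lost and the C8 enolate recombines with the π-allyl cation on the face opposite to C11, that is cis to H9; the quaternary C8 so formed blocks aromatization.

Step 6
Reactants: 7 8-allyl enedione
Product: 9 10α-propionyloxy-10β-vinyl enone, via bromomagnesium alkoxide 8 (not isolated)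
Conditions: CH2=CHMgBr, CeCl3, THF, −78 °C; then (EtCO)2O, DMAP, −78 → 0 °C
Reagents that add atoms: vinylmagnesium bromide, C=C[Mg]Br; propionic anhydride, CCC(=O)OC(=O)CC
Why: 1,2-Addition of the CH2=CHMgBr–CeCl3 reagent should take place at the less hindered C10 carbonyl (C7 is flanked by the quaternary C8) from the convex β face of the cis-fused bicycle, opposite to ring C, which sets C10 with oxygen α; the alkoxide is acylated in the same flask.

Step 7
Reactants: 9 10α-propionyloxy-10β-vinyl enone
Product: 10 keto lactone (19,10-lactone cis-fused to ring B; H5β; C7 ketone)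
Conditions: LiN(i-Pr)2, THF, −78 °C; NH4Cl (aq)
Reagents that add atoms: none
Why: Intramolecular Michael addition (5-exo-trig) of the propionate enolate to C5 of the enone, where the short tether forces a cis-fused lactone so that C4 enters on the α face and H5 becomes β; the C4 methine is epimerizable and is erased in step 9.

Step 8
Reactants: 10 keto lactone
Product: 12 6-diazo-7-ketone, via 6-trifluoroacetyl-7-ketone 11 (not isolated)
Conditions: LiN(SiMe3)2, THF, −78 °C; CF3CO2CH2CF3; NH4Cl (aq); then MsN3, Et3N, H2O, MeCN, 25 °C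
Reagents that add atoms: 2,2,2-trifluoroethyl trifluoroacetate, O=C(OCC(F)(F)F)C(F)(F)F (its CF3CO group stays only in 11); methanesulfonyl azide, CS(=O)(=O)N=[N+]=[N-]
Why: Detrifluoroacetylative Regitz diazo transfer, which should be regiospecific because the C7 ketone has a single enolizable neighbor (C6; C8 is quaternary) and the ketone is more acidic than the lactone; no stereocenter is created.

Step 9
Reactants: 12 6-diazo-7-ketone
Product: 13 aldol adduct (C4 quaternary; (3S)-hydroxyallyl group on the face of the 10-vinyl group)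
Conditions: LiN(i-Pr)2, THF, −78 °C; acrolein; NH4Cl (aq), −78 °C
Reagents that add atoms: acrolein, C=CC=O
Why: Aldol addition of the lactone lithium enolate (the diazo ketone has no α-hydrogen) to acrolein, in which the aldehyde approaches C4 anti to the C5–C6 bond, on the face of the C10 vinyl group, and a closed Zimmerman–Traxler transition state with the vinyl group equatorial gives the C3 configuration that becomes 3β-OH.

Step 10
Reactants: 13 aldol adduct
Product: 14 3-O-triethylsilyl diazo ketone
Conditions: Et3SiCl, imidazole, DMAP (cat.), DMF, 25 °C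
Reagents that add atoms: chlorotriethylsilane, CC[Si](Cl)(CC)CC
Why: Silylation of the secondary alcohol blocks retro-aldol cleavage and intramolecular trapping of the later ketene; no stereocenter is affected.

Step 11
Reactants: 14 3-O-triethylsilyl diazo ketone
Product: 17 6β-(2-trimethylsilylethyl) ester with five-membered ring B, via ketene 15 (not isolated), via C6-epimeric ester 16 (not isolated)
Conditions: hν (300 nm), Me3SiCH2CH2OH (10 equiv), THF, 25 °C; then KOt-Bu (0.3 equiv), t-BuOH, 25 °C
Reagents that add atoms: 2-(trimethylsilyl)ethanol, C[Si](C)(C)CCO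
Why: Excitation of the s-cis-locked cyclic α-diazo ketone expels N2 with a concerted 1,2-shift of the C7–C8 bond from the carbonyl carbon C7 to the diazo carbon C6 (photochemical Wolff rearrangement), and the ketene 15 adds the alcohol. The closest known reaction type is the Wolff ring contraction of 2-diazocycloalkanones to cycloalkanecarboxylates. Ring B is closed as the five-membered ring by this 1,2-alkyl shift (ring contraction of the six-membered diazo ketone), and the migrating quaternary C8 keeps its configuration. The only new stereocenter, C6, is first formed by protonation of the ester enol from the open β face (mainly the 6α-ester 16) and is then corrected by KOt-Bu under thermodynamic control, because the 6β-ester on the convex face avoids the quaternary C4 and C14 on the concave α face. The step needs migration from C7 to C6 only and no carbene side reactions (1,2-hydride shift from C5, insertion, cyclopropanation of the three alkenes); the quaternary C8 leaves C6 as the only site for the diazo group, and the ring holds the diazo ketone s-cis so that loss of N2 and migration are concerted.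

Step 12
Reactants: 17 6β-(2-trimethylsilylethyl) ester with five-membered ring B
Product: 18 13-O-TBS 12-oxo-16-ene (ring D closed)
Conditions: Pd(OAc)2 (10 mol%), O2 (1 atm), DMSO, 45 °C
Reagents that add atoms: none
Why: Saegusa–Ito-type oxidative cycloalkenylation of a silyl enol ether with a pendant allyl group, in which divalent palladium metalates C13 of the enediol ether, the C8 allyl group inserts 5-exo (C13–C16 bond) and β-hydride elimination of H16 gives the exocyclic methylene; closure through C13 and not C12 is expected from ring size (five against six), the bridge fixes C13, and O12 loses its silyl group to become the ketone.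

Step 13
Reactants: 18 13-O-TBS 12-oxo-16-ene
Product: 19 15α-alcohol
Conditions: SeO2 (0.3 equiv), t-BuOOH, CH2Cl2, 25 °C
Reagents that add atoms: tert-butyl hydroperoxide, CC(C)(C)OO
Why: Selenium dioxide allylic oxidation (ene reaction then 2,3-sigmatropic shift) at the only allylic C–H position of the 1,1-disubstituted alkene (C15; C13 is quaternary), with oxygen expected on the more open exo (α) face; this center is reset in steps 14 and 15.

Step 14
Reactants: 19 15α-alcohol
Product: 20 12,15-diketone
Conditions: Dess–Martin periodinane, pyridine, CH2Cl2, 0 → 25 °C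
Reagents that add atoms: none
Why: Dess–Martin oxidation of the allylic alcohol to the exocyclic enone, at which any 15-epimer or enone already formed in step 13 converges.

Step 15
Reactants: 20 12,15-diketone
Product: 21 12α,15β-diol
Conditions: NaBH4, CeCl3·7H2O, MeOH, −78 → 0 °C
Reagents that add atoms: none
Why: Luche reduction of both ketones, in which hydride should reach C15 from the exo face (the endo face is screened by the axial hydrogen on C11) to give the 15β (endo) alcohol, and C12 along the equatorial path from the β side (the α side is blocked by the syn-axial C10) to give the axial 12α alcohol; CeCl3 keeps the enone reduction 1,2 and the esters are not touched.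

Step 16
Reactants: 21 12α,15β-diol
Product: 22 fully protected 12α,15β-dihydroxygibberellic acid (3-O-TES; 13-O-TBS; 7-(2-trimethylsilylethyl) ester)
Conditions: second-generation Grubbs catalyst RuCl2(H2IMes)(PCy3)(=CHPh) (5 mol%), CH2Cl2, 40 °C
Reagents that add atoms: none
Why: Ring-closing metathesis of the vinyl groups on C10 and C3, which are cis on the lactone ring, should close ring A as the cyclohexene with the C1=C2 bond, while the 1,1-disubstituted C16 alkene is too hindered to take part.

Step 17
Reactants: 22 fully protected 12α,15β-dihydroxygibberellic acid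
Product: 23 12α,15β-dihydroxygibberellic acid (the target gibberellin)
Conditions: Bu4NF, AcOH, THF, 25 → 40 °C
Reagents that add atoms: none
Why: Fluoride cleaves the two silyl ethers and fragments the 2-(trimethylsilyl)ethyl ester to the acid, and the acetic acid buffer protects the base-sensitive allylic lactone of ring A.

**Compound list**

1 | 2,5-dihydroxybenzoic acid | OC(=O)c1cc(O)ccc1O | starting material
2 | allyl 2,5-dihydroxybenzoate | C=CCOC(=O)c1cc(O)ccc1O | intermediate
3 | butane-2,3-dione | CC(=O)C(C)=O | starting material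
4 | 2,3-bis(tert-butyldimethylsilyloxy)buta-1,3-diene | C=C(O[Si](C)(C)C(C)(C)C)C(=C)O[Si](C)(C)C(C)(C)C | intermediate
5 | allyl 3,6-dioxocyclohexa-1,4-diene-1-carboxylate | C=CCOC(=O)C1=CC(=O)C=CC1=O | intermediate
6 | cis-fused Diels–Alder adduct (allyl ester on C8 cis to H9; C7 and C10 ketones; C5=C6; C12=C13 bis-TBS enediol ether) | C=CCOC(=O)[C@]12CC(O[Si](C)(C)C(C)(C)C)=C(O[Si](C)(C)C(C)(C)C)C[C@H]1C(=O)C=CC2=O | intermediate
7 | 8-allyl enedione (allyl on C8 cis to H9) | C=CC[C@]12CC(O[Si](C)(C)C(C)(C)C)=C(O[Si](C)(C)C(C)(C)C)C[C@H]1C(=O)C=CC2=O | intermediate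
8 | bromomagnesium alkoxide (10β-vinyl; 10α-OMgBr) | C=CC[C@]12CC(O[Si](C)(C)C(C)(C)C)=C(O[Si](C)(C)C(C)(C)C)C[C@H]1[C@@](C=C)(O[Mg]Br)C=CC2=O | intermediate
9 | 10α-propionyloxy-10β-vinyl enone | C=CC[C@]12CC(O[Si](C)(C)C(C)(C)C)=C(O[Si](C)(C)C(C)(C)C)C[C@H]1[C@@](C=C)(OC(=O)CC)C=CC2=O | intermediate
10 | keto lactone (19,10-lactone cis-fused to ring B; H5β; C7 ketone; C4 methyl drawn trans to C6, this center is inconsequential) | C=CC[C@]12CC(O[Si](C)(C)C(C)(C)C)=C(O[Si](C)(C)C(C)(C)C)C[C@H]1[C@@]3(C=C)OC(=O)[C@H](C)[C@H]3CC2=O | intermediate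
11 | 6-trifluoroacetyl-7-ketone (C6 enolizable, drawn without configuration) | C=CC[C@]12CC(O[Si](C)(C)C(C)(C)C)=C(O[Si](C)(C)C(C)(C)C)C[C@H]1[C@@]3(C=C)OC(=O)[C@H](C)[C@H]3C(C(=O)C(F)(F)F)C2=O | intermediate
12 | 6-diazo-7-ketone | C=CC[C@]12CC(O[Si](C)(C)C(C)(C)C)=C(O[Si](C)(C)C(C)(C)C)C[C@H]1[C@@]3(C=C)OC(=O)[C@H](C)[C@H]3C(=[N+]=[N-])C2=O | intermediate
13 | aldol adduct (C4 quaternary; (3S)-hydroxyallyl group on the face of the 10-vinyl group) | C=CC[C@]12CC(O[Si](C)(C)C(C)(C)C)=C(O[Si](C)(C)C(C)(C)C)C[C@H]1[C@@]3(C=C)OC(=O)[C@](C)([C@@H](O)C=C)[C@H]3C(=[N+]=[N-])C2=O | intermediate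
14 | 3-O-triethylsilyl diazo ketone | C=CC[C@]12CC(O[Si](C)(C)C(C)(C)C)=C(O[Si](C)(C)C(C)(C)C)C[C@H]1[C@@]3(C=C)OC(=O)[C@](C)([C@@H](O[Si](CC)(CC)CC)C=C)[C@H]3C(=[N+]=[N-])C2=O | intermediate
15 | ketene (ring B five-membered; C6=C7=O) | C=CC[C@]12CC(O[Si](C)(C)C(C)(C)C)=C(O[Si](C)(C)C(C)(C)C)C[C@H]1[C@@]3(C=C)OC(=O)[C@](C)([C@@H](O[Si](CC)(CC)CC)C=C)[C@H]3C2=C=O | intermediate
16 | C6-epimeric ester (6α-CO2CH2CH2SiMe3) | C=CC[C@]12CC(O[Si](C)(C)C(C)(C)C)=C(O[Si](C)(C)C(C)(C)C)C[C@H]1[C@@]3(C=C)OC(=O)[C@](C)([C@@H](O[Si](CC)(CC)CC)C=C)[C@H]3[C@H]2C(=O)OCC[Si](C)(C)C | intermediate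
17 | 6β-(2-trimethylsilylethyl) ester with five-membered ring B | C=CC[C@]12CC(O[Si](C)(C)C(C)(C)C)=C(O[Si](C)(C)C(C)(C)C)C[C@H]1[C@@]3(C=C)OC(=O)[C@](C)([C@@H](O[Si](CC)(CC)CC)C=C)[C@H]3[C@@H]2C(=O)OCC[Si](C)(C)C | intermediate
18 | 13-O-TBS 12-oxo-16-ene (ring D closed; C13–C16 bond) | C=C1C[C@]23C[C@@]1(O[Si](C)(C)C(C)(C)C)C(=O)C[C@H]2[C@@]4(C=C)OC(=O)[C@](C)([C@@H](O[Si](CC)(CC)CC)C=C)[C@H]4[C@@H]3C(=O)OCC[Si](C)(C)C | intermediate
19 | 15α-alcohol (exo hydroxyl, syn to C14) | C=C1[C@H](O)[C@]23C[C@@]1(O[Si](C)(C)C(C)(C)C)C(=O)C[C@H]2[C@@]4(C=C)OC(=O)[C@](C)([C@@H](O[Si](CC)(CC)CC)C=C)[C@H]4[C@@H]3C(=O)OCC[Si](C)(C)C | intermediate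
20 | 12,15-diketone | C=C1C(=O)[C@]23C[C@@]1(O[Si](C)(C)C(C)(C)C)C(=O)C[C@H]2[C@@]4(C=C)OC(=O)[C@](C)([C@@H](O[Si](CC)(CC)CC)C=C)[C@H]4[C@@H]3C(=O)OCC[Si](C)(C)C | intermediate
21 | 12α,15β-diol | C=C1[C@@H](O)[C@]23C[C@@]1(O[Si](C)(C)C(C)(C)C)[C@@H](O)C[C@H]2[C@@]4(C=C)OC(=O)[C@](C)([C@@H](O[Si](CC)(CC)CC)C=C)[C@H]4[C@@H]3C(=O)OCC[Si](C)(C)C | intermediate
22 | fully protected 12α,15β-dihydroxygibberellic acid (3-O-TES; 13-O-TBS; 7-(2-trimethylsilylethyl) ester) | C=C1[C@@H](O)[C@]23C[C@@]1(O[Si](C)(C)C(C)(C)C)[C@@H](O)C[C@H]2[C@@]12C=C[C@H](O[Si](CC)(CC)CC)[C@@](C)(C(=O)O1)[C@H]2[C@@H]3C(=O)OCC[Si](C)(C)C | intermediate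
23 | 12α,15β-dihydroxygibberellic acid (the target gibberellin) | C=C1[C@@H](O)[C@]23C[C@@]1(O)[C@@H](O)C[C@H]2[C@@]12C=C[C@H](O)[C@@](C)(C(=O)O1)[C@H]2[C@@H]3C(=O)O | target

**Step count and risks**

Total step count: 17. Longest linear sequence: 16 steps (1 → 2 → 5 → 6 → … → 23; step 2 makes the diene 4 on a side branch).

Steps most likely to fail:

1. Step 12. The cycloalkenylation has close precedent only for simple silyl enol ethers; on the 1,2-bis(silyloxy)alkene, palladium may dehydrosilylate the enediol ether (Saegusa-type oxidation) or metalate C12 instead of C13, and the other alkenes may interfere. Fallback, from 17 back to 18: replace the organopalladium closure by an oxidative radical cyclization. Cu(OTf)2/Cu2O in MeCN at 0 °C should oxidize the enediol ether to its radical cation; after loss of the silyl group on O12 the C13 radical closes 5-exo onto the allyl group, and divalent copper oxidizes the primary C17 radical to the terminal alkene. This gives 18 directly with no new intermediate.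

2. Step 9. Facial selectivity at the aldehyde may be poor (open instead of closed transition state), which would give the wrong C3 configuration. Fallback, from 12 back to 13: set C3 by a reagent instead of by the aldol transition state. The crude aldol product, mainly the 3-epi adduct F1, is oxidized with Dess–Martin periodinane to the vinyl ketone F2. Corey–Bakshi–Shibata reduction ((R)-Me-CBS, catecholborane, toluene, −78 °C; quaternary C4 as the large group) should then give 13.

3. Step 15. Hydride may also attack C15 from the endo face, because the exo face is crowded by the C7 ester, so that the 15α-alcohol is regenerated. Fallback, from 19 back to 21: invert C15 by substitution instead of by reduction. NaBH4 (MeOH, −40 °C) reduces only the C12 ketone of 19 to the 12α,15α-diol F3. A Mitsunobu reaction (4-nitrobenzoic acid, PPh3, DIAD, THF, 0 °C) at the more reactive allylic C15 hydroxyl gives the 15β-(4-nitrobenzoate) F4 with inversion, and K2CO3 in MeOH removes the ester to give 21.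

Further compounds
F0 | step 12 | none | none
F1 | step 9 | 3-epi aldol adduct | C=CC[C@]12CC(O[Si](C)(C)C(C)(C)C)=C(O[Si](C)(C)C(C)(C)C)C[C@H]1[C@@]3(C=C)OC(=O)[C@](C)([C@H](O)C=C)[C@H]3C(=[N+]=[N-])C2=O
F2 | step 9 | vinyl ketone (C3 ketone) | C=CC[C@]12CC(O[Si](C)(C)C(C)(C)C)=C(O[Si](C)(C)C(C)(C)C)C[C@H]1[C@@]3(C=C)OC(=O)[C@](C)(C(=O)C=C)[C@H]3C(=[N+]=[N-])C2=O
F3 | step 15 | 12α,15α-diol | C=C1[C@H](O)[C@]23C[C@@]1(O[Si](C)(C)C(C)(C)C)[C@@H](O)C[C@H]2[C@@]4(C=C)OC(=O)[C@](C)([C@@H](O[Si](CC)(CC)CC)C=C)[C@H]4[C@@H]3C(=O)OCC[Si](C)(C)C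
F4 | step 15 | 15β-(4-nitrobenzoate) | C=C1[C@@H](OC(=O)c5ccc(cc5)[N+](=O)[O-])[C@]23C[C@@]1(O[Si](C)(C)C(C)(C)C)[C@@H](O)C[C@H]2[C@@]4(C=C)OC(=O)[C@](C)([C@@H](O[Si](CC)(CC)CC)C=C)[C@H]4[C@@H]3C(=O)OCC[Si](C)(C)C
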